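## Retrosynthetic overview

1. The strategy rests on ring A (C1′ cinnamoyl carbon, C2′ OH, C3′ carrying chain carbon C5 of ring D–C1–C2–C3(OH)–C4–C5–C6=C7–ring C, C4′ OH, C5′ H, C6′ OMe), a 2-alkyl-5-methoxyresorcinol. It is cut into a 4-alkyl-3-tert-butoxycyclobutenone and methoxyacetylene, which form C3′–C4′, C4′–C5′ and C6′–C1′ (the liberated phenol carbon being called C4′) and close ring A. Ring A is the only ring made; rings B, C and D are bought as benzenes.
2. The liberated phenol then directs a formyl group to its own ortho carbon, the ring CH next to C6′. Both flanking oxygens end as OH, so numbering the finished ring from the acyl carbon only exchanges the labels 1′/5′ and 2′/4′. The formyl group becomes the methyl ketone, a Claisen–Schmidt condensation adds ring B, and one acid step removes all protecting groups.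
3. The cyclobutenone comes from the ketene of a C5-branched carboxylic acid and tert-butoxyacetylene.
4. The acid comes from an Ireland–Claisen rearrangement of an (R,E)-1-arylallyl acetate, which sets C5 and the C6=C7 styrene.
5. The allylic alcohol comes from an asymmetric alkenylzinc addition of a C1–C6 alkyne to the ring C aldehyde. The alkyne comes from Brown allylation of the ring D aldehyde (sets C3), ozonolysis and Ohira–Bestmann homologation.

Key step: step 13

Assumption: tert-butoxyacetylene is taken as a purchasable ynol ether and is used cold and freshly distilled.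

Shorthand in names: Q = (1E,3R,5S)-5-[(tert-butyldimethylsilyl)oxy]-1,7-bis[4-(methoxymethoxy)phenyl]hept-1-en-3-yl, the protected chain bonded through chain carbon C5 (C3 of the heptenyl name).

## Route

Step 1
Reactants: 1 methyl 3-(4-hydroxyphenyl)propanoate
Product: 2 methyl 3-[4-(methoxymethoxy)phenyl]propanoate
Conditions: MOMCl, i-Pr2NEt, CH2Cl2, 0 °C → rt
Reagents that add atoms: chloromethyl methyl ether, COCCl
Why: O-alkylation of the phenol by the oxocarbenium-type chloride under amine base gives the base-stable acetal that masks the ring D phenol until the last step.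

Step 2
Reactants: 2 methyl 3-[4-(methoxymethoxy)phenyl]propanoate
Product: 4 3-[4-(methoxymethoxy)phenyl]propanal, via aluminium hemiacetal 3 (not isolated)
Conditions: i-Bu2AlH (1.05 equiv), CH2Cl2, −78 °C; MeOH, then aq. potassium sodium tartrate
Reagents that add atoms: none
Why: Partial ester reduction should stop at the tetrahedral aluminium hemiacetal, which is stable at −78 °C and collapses to the aldehyde only on work-up.

Step 3
Reactants: 4 3-[4-(methoxymethoxy)phenyl]propanal
Product: 6 (3S)-1-[4-(methoxymethoxy)phenyl]hex-5-en-3-ol, via borinate ester 5 (not isolated)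
Conditions: (+)-Ipc2B(allyl) (pentane solution), Et2O, −78 °C; then NaOH, H2O2, 0 °C → rt
Reagents that add atoms: (+)-B-allyldiisopinocampheylborane, C=CCB([C@H]1C[C@H]2C[C@@H]([C@@H]1C)C2(C)C)[C@H]1C[C@H]2C[C@@H]([C@@H]1C)C2(C)C
Why: Brown asymmetric allylboration through a closed chair transition state; the isopinocampheyl groups of the (−)-α-pinene series should deliver allyl to the Re face of the aldehyde, which sets C3 as (S) under reagent control.

Step 4
Reactants: 6 (3S)-1-[4-(methoxymethoxy)phenyl]hex-5-en-3-ol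
Product: 7 tert-butyl{[(3S)-1-[4-(methoxymethoxy)phenyl]hex-5-en-3-yl]oxy}dimethylsilane
Conditions: TBSCl, imidazole, DMF, rt
Reagents that add atoms: tert-butyldimethylsilyl chloride, CC(C)(C)[Si](C)(C)Cl
Why: Imidazole-promoted silylation of the secondary alcohol; the silyl ether survives the basic and organometallic steps and leaves under milder acid than an alkyl acetal would.

Step 5
Reactants: 7 tert-butyl{[(3S)-1-[4-(methoxymethoxy)phenyl]hex-5-en-3-yl]oxy}dimethylsilane
Product: 9 (3S)-3-[(tert-butyldimethylsilyl)oxy]-5-[4-(methoxymethoxy)phenyl]pentanal, via ozonide 8 (not isolated)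
Conditions: O3, CH2Cl2, −78 °C (to the first blue tint); PPh3, −78 °C → rt
Reagents that add atoms: ozone, [O-][O+]=O
Why: Ozonolysis with reductive work-up cleaves the terminal alkene, which is far more reactive toward ozone than the mono-oxygenated benzene ring, and leaves C3 untouched.

Step 6
Reactants: 9 (3S)-3-[(tert-butyldimethylsilyl)oxy]-5-[4-(methoxymethoxy)phenyl]pentanal
Product: 10 tert-butyl{[(3S)-1-[4-(methoxymethoxy)phenyl]hex-5-yn-3-yl]oxy}dimethylsilane
Conditions: dimethyl (1-diazo-2-oxopropyl)phosphonate, K2CO3, MeOH, 0 °C → rt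
Reagents that add atoms: dimethyl (1-diazo-2-oxopropyl)phosphonate, CC(=O)C(=[N+]=[N-])P(=O)(OC)OC
Why: Ohira–Bestmann (Seyferth–Gilbert) homologation turns the aldehyde into the terminal alkyne under base mild enough to spare the β-silyloxy aldehyde.

Step 7
Reactants: 11 4-hydroxybenzaldehyde
Product: 12 4-(methoxymethoxy)benzaldehyde
Conditions: MOMCl, i-Pr2NEt, CH2Cl2, 0 °C → rt
Reagents that add atoms: chloromethyl methyl ether, COCCl
Why: The same phenol O-alkylation gives the protected aldehyde that serves as ring C in step 8 and as ring B in step 18.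

Step 8
Reactants: 10 tert-butyl{[(3S)-1-[4-(methoxymethoxy)phenyl]hex-5-yn-3-yl]oxy}dimethylsilane; 12 4-(methoxymethoxy)benzaldehyde
Product: 15 (1R,2E,5S)-5-[(tert-butyldimethylsilyl)oxy]-1,7-bis[4-(methoxymethoxy)phenyl]hept-2-en-1-ol, via alkenylborane 13 (not isolated), via alkenylzinc 14 (not isolated)
Conditions: Cy2BH, toluene, 0 °C → rt; Me2Zn, −78 °C; (+)-MIB (5 mol %), 12, −10 °C; aq. NH4Cl
Reagents that add atoms: none
Why: Syn hydroboration fixes the (E)-alkene, boron-to-zinc exchange gives the alkenylzinc, and the amino-alcohol-catalysed addition to the aryl aldehyde is ligand-controlled; (+)-MIB, the antipode of the ligand that gives (S)-1-phenylpropan-1-ol from PhCHO and Et2Zn, should direct addition to the Re face and set the carbinol as (R).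

Step 9
Reactants: 15 (1R,2E,5S)-5-[(tert-butyldimethylsilyl)oxy]-1,7-bis[4-(methoxymethoxy)phenyl]hept-2-en-1-ol
Product: 16 (1R,2E,5S)-5-[(tert-butyldimethylsilyl)oxy]-1,7-bis[4-(methoxymethoxy)phenyl]hept-2-en-1-yl acetate
Conditions: Ac2O, Et3N, DMAP (cat.), CH2Cl2, 0 °C; filtered through Et3N-deactivated silica
Reagents that add atoms: acetic anhydride, CC(=O)OC(C)=O
Why: DMAP-catalysed acylation under basic conditions keeps the ionisable 1-arylallyl ester away from acid, so the carbinol configuration should be retained.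

Step 10
Reactants: 16 (1R,2E,5S)-5-[(tert-butyldimethylsilyl)oxy]-1,7-bis[4-(methoxymethoxy)phenyl]hept-2-en-1-yl acetate
Product: 19 (3S,5S)-5-[(tert-butyldimethylsilyl)oxy]-7-[4-(methoxymethoxy)phenyl]-3-{(E)-2-[4-(methoxymethoxy)phenyl]ethenyl}heptanoic acid, via silyl ketene acetal 17 (not isolated), via trimethylsilyl ester 18 (not isolated)
Conditions: LiN(i-Pr)2, TMSCl, THF, −78 °C → rt; aqueous work-up at pH 5
Reagents that add atoms: none
Why: Ireland–Claisen rearrangement; the chair transition state with the aryl group equatorial transfers the (R)-carbinol configuration suprafacially across the (E)-allyl unit, which sets C5 in the required sense and forms the (E)-C6=C7 styrene.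

Step 11
Reactants: 19 (3S,5S)-5-[(tert-butyldimethylsilyl)oxy]-7-[4-(methoxymethoxy)phenyl]-3-{(E)-2-[4-(methoxymethoxy)phenyl]ethenyl}heptanoic acid; 20 tert-butoxyacetylene
Product: 23 3-tert-butoxy-4-Q-cyclobut-2-en-1-one (both epimers at the ring carbon), via acid chloride 21 (not isolated), via ketene 22 (not isolated)
Conditions: 1-chloro-N,N,2-trimethylprop-1-en-1-amine, CH2Cl2, 0 °C → rt; then added slowly to 20 (3 equiv), Et3N, CH2Cl2, 0 °C → rt
Reagents that add atoms: none
Why: The chloroenamine makes the acid chloride without free HCl, Et3N dehydrohalogenates it to the aldoketene, and the known ketene–ynol ether [2+2] cycloaddition (nucleophilic CH carbon to the ketene carbonyl carbon) gives the 4-alkyl-3-alkoxycyclobutenone; the new ring stereocentre is uncontrolled and is destroyed in step 13.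

Step 12
Reactants: 24 2-chloro-1,1-dimethoxyethane
Product: 26 methoxyacetylene, via sodium methoxyacetylide 25 (not isolated)
Conditions: NaNH2 (3 equiv), liquid NH3, −33 °C; then cold aq. NaCl, −70 → 20 °C, distilled into cold toluene
Reagents that add atoms: none
Why: Twofold base-induced elimination (loss of HCl and of methanol) gives the sodium acetylide, and protonation frees the volatile ynol ether, which is kept as a cold toluene solution.

Step 13
Reactants: 23 3-tert-butoxy-4-Q-cyclobut-2-en-1-one; 26 methoxyacetylene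
Product: 31 3-tert-butoxy-5-methoxy-2-Q-phenol, via vinylketene 27 (not isolated), via vinylcyclobutenone 28 (not isolated), via dienylketene 29 (not isolated), via cyclohexadienone 30 (not isolated)
Conditions: 26 (5 equiv), toluene, sealed tube, 80 °C then 110 °C; then K2CO3, MeOH, rt
Reagents that add atoms: none
Why: Heat opens cyclobutenone 23 by four-electron electrocyclic ring opening (chain rotating outward) to the tert-butoxy vinylketene 27, whose ketene carbon is attacked by the nucleophilic CH terminus of ynol ether 26 in a regioselective [2+2] cycloaddition to 28 (bonds C4′–C5′ and C6′–C1′), and 28 opens in turn to dienylketene 29. Ring A closes by thermal six-electron (disrotatory) electrocyclisation of 29, which forms C3′–C4′ and gives cyclohexadienone 30, and tautomerisation delivers phenol 31. The closest known reaction is the Danheiser benzannulation of cyclobutenones with alkoxy- and siloxyacetylenes, together with the known thermal opening of 3-alkoxycyclobutenones to ketenes. No stereocentre is created: the ring stereocentre of 23 is destroyed, while C5 and C3 lie outside the reacting array and cannot epimerise under neutral heating. The step needs regiocontrol (OMe para to the chain, secured by the polarisation of the ynol ether toward the ketene carbonyl carbon) and a preference of the ketene for the ynol ether over the styrene and over itself (secured by excess 26 and by the poor ketenophilicity of a 1,2-disubstituted styrene). A brief K2CO3/MeOH treatment returns any phenol that a ketene has acylated.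

Step 14
Reactants: 31 3-tert-butoxy-5-methoxy-2-Q-phenol
Product: 33 4-tert-butoxy-2-hydroxy-6-methoxy-3-Q-benzaldehyde, via benzylic alcohol 32 (not isolated)
Conditions: MgCl2, Et3N, (CH2O)n, MeCN, reflux; aq. NH4Cl
Reagents that add atoms: formaldehyde (as paraformaldehyde), C=O
Why: Casnati–Skattebøl ortho-formylation; the magnesium phenoxide delivers formaldehyde to the only free ortho carbon (between C–OH and C6′), a second formaldehyde oxidises the benzylic alkoxide by hydride transfer, and the basic medium spares the acid-labile groups; this carbon is C1′ of the target once the ring is numbered from the acyl carbon.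

Step 15
Reactants: 33 4-tert-butoxy-2-hydroxy-6-methoxy-3-Q-benzaldehyde
Product: 34 4-tert-butoxy-6-methoxy-2-(methoxymethoxy)-3-Q-benzaldehyde
Conditions: NaH, MOMCl, THF–DMF, 0 °C → rt
Reagents that add atoms: chloromethyl methyl ether, COCCl
Why: The sodium phenoxide of the hydrogen-bonded salicylaldehyde is O-alkylated, which removes the acidic proton before the Grignard and aldol steps.

Step 16
Reactants: 34 4-tert-butoxy-6-methoxy-2-(methoxymethoxy)-3-Q-benzaldehyde
Product: 35 1-[4-tert-butoxy-6-methoxy-2-(methoxymethoxy)-3-Q-phenyl]ethan-1-ol (both carbinol epimers)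
Conditions: MeMgBr, THF, −78 → 0 °C; aq. NH4Cl
Reagents that add atoms: methylmagnesium bromide, C[Mg]Br
Why: Grignard addition to the non-enolisable aldehyde; the new carbinol centre is uncontrolled and is removed in step 17.

Step 17
Reactants: 35 1-[4-tert-butoxy-6-methoxy-2-(methoxymethoxy)-3-Q-phenyl]ethan-1-ol
Product: 36 1-[4-tert-butoxy-6-methoxy-2-(methoxymethoxy)-3-Q-phenyl]ethan-1-one
Conditions: Dess–Martin periodinane, NaHCO3, CH2Cl2, 0 °C → rt
Reagents that add atoms: none
Why: Buffered Dess–Martin oxidation of the benzylic alcohol gives the methyl ketone without touching the styrene, the acetals or the silyl ether.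

Step 18
Reactants: 36 1-[4-tert-butoxy-6-methoxy-2-(methoxymethoxy)-3-Q-phenyl]ethan-1-one; 12 4-(methoxymethoxy)benzaldehyde
Product: 38 (E)-1-[4-tert-butoxy-6-methoxy-2-(methoxymethoxy)-3-Q-phenyl]-3-[4-(methoxymethoxy)phenyl]prop-2-en-1-one, via aldol 37 (not isolated)
Conditions: KOH, EtOH–THF, rt
Reagents that add atoms: none
Why: Claisen–Schmidt condensation; the methyl ketone enolate adds to the non-enolisable aldehyde and E1cB dehydration gives the thermodynamically preferred (E)-enone, while C5 is not acidic enough to be touched by hydroxide.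

Step 19
Reactants: 38 (E)-1-[4-tert-butoxy-6-methoxy-2-(methoxymethoxy)-3-Q-phenyl]-3-[4-(methoxymethoxy)phenyl]prop-2-en-1-one
Product: 39 calyxin A, (E)-1-{2,4-dihydroxy-3-[(1E,3R,5S)-5-hydroxy-1,7-bis(4-hydroxyphenyl)hept-1-en-3-yl]-6-methoxyphenyl}-3-(4-hydroxyphenyl)prop-2-en-1-one
Conditions: HCl (1.25 M in MeOH), THF, 0 °C → rt
Reagents that add atoms: none
Why: Acid-catalysed methanolysis should remove the four aryl acetals, the silyl ether and the tert-butyl ether (a vinylogous tert-butyl ester, para to the ketone) in one global deprotection without touching either stereocentre.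

## Compound list

1 | methyl 3-(4-hydroxyphenyl)propanoate | COC(=O)CCc1ccc(O)cc1 | starting material
2 | methyl 3-[4-(methoxymethoxy)phenyl]propanoate | COC(=O)CCc1ccc(OCOC)cc1 | intermediate
3 | diisobutylaluminium hemiacetal formed from 2 | COC(CCc1ccc(OCOC)cc1)O[Al](CC(C)C)CC(C)C | intermediate
4 | 3-[4-(methoxymethoxy)phenyl]propanal | O=CCCc1ccc(OCOC)cc1 | intermediate
5 | diisopinocampheylborinate ester of 6 | C=CC[C@@H](OB([C@H]1C[C@H]2C[C@@H]([C@@H]1C)C2(C)C)[C@H]1C[C@H]2C[C@@H]([C@@H]1C)C2(C)C)CCc1ccc(OCOC)cc1 | intermediate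
6 | (3S)-1-[4-(methoxymethoxy)phenyl]hex-5-en-3-ol | C=CC[C@@H](O)CCc1ccc(OCOC)cc1 | intermediate
7 | tert-butyl{[(3S)-1-[4-(methoxymethoxy)phenyl]hex-5-en-3-yl]oxy}dimethylsilane | C=CC[C@@H](O[Si](C)(C)C(C)(C)C)CCc1ccc(OCOC)cc1 | intermediate
8 | ozonide (1,2,4-trioxolane) of 7 | O1OC(C[C@@H](O[Si](C)(C)C(C)(C)C)CCc2ccc(OCOC)cc2)OC1 | intermediate
9 | (3S)-3-[(tert-butyldimethylsilyl)oxy]-5-[4-(methoxymethoxy)phenyl]pentanal | O=CC[C@@H](O[Si](C)(C)C(C)(C)C)CCc1ccc(OCOC)cc1 | intermediate
10 | tert-butyl{[(3S)-1-[4-(methoxymethoxy)phenyl]hex-5-yn-3-yl]oxy}dimethylsilane | C#CC[C@@H](O[Si](C)(C)C(C)(C)C)CCc1ccc(OCOC)cc1 | intermediate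
11 | 4-hydroxybenzaldehyde | O=Cc1ccc(O)cc1 | starting material
12 | 4-(methoxymethoxy)benzaldehyde | O=Cc1ccc(OCOC)cc1 | intermediate
13 | (E)-alkenyl(dicyclohexyl)borane from 10 | C1CCCCC1B(/C=C/C[C@@H](O[Si](C)(C)C(C)(C)C)CCc1ccc(OCOC)cc1)C1CCCCC1 | intermediate
14 | (E)-alkenyl(methyl)zinc from 13 | C[Zn]/C=C/C[C@@H](O[Si](C)(C)C(C)(C)C)CCc1ccc(OCOC)cc1 | intermediate
15 | (1R,2E,5S)-5-[(tert-butyldimethylsilyl)oxy]-1,7-bis[4-(methoxymethoxy)phenyl]hept-2-en-1-ol | O[C@@H](c1ccc(OCOC)cc1)/C=C/C[C@@H](O[Si](C)(C)C(C)(C)C)CCc1ccc(OCOC)cc1 | intermediate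
16 | (1R,2E,5S)-5-[(tert-butyldimethylsilyl)oxy]-1,7-bis[4-(methoxymethoxy)phenyl]hept-2-en-1-yl acetate | CC(=O)O[C@@H](c1ccc(OCOC)cc1)/C=C/C[C@@H](O[Si](C)(C)C(C)(C)C)CCc1ccc(OCOC)cc1 | intermediate
17 | O-trimethylsilyl ketene acetal of 16 | C=C(O[Si](C)(C)C)O[C@@H](c1ccc(OCOC)cc1)/C=C/C[C@@H](O[Si](C)(C)C(C)(C)C)CCc1ccc(OCOC)cc1 | intermediate
18 | trimethylsilyl ester of 19 | C[Si](C)(C)OC(=O)C[C@@H](/C=C/c1ccc(OCOC)cc1)C[C@@H](O[Si](C)(C)C(C)(C)C)CCc1ccc(OCOC)cc1 | intermediate
19 | (3S,5S)-5-[(tert-butyldimethylsilyl)oxy]-7-[4-(methoxymethoxy)phenyl]-3-{(E)-2-[4-(methoxymethoxy)phenyl]ethenyl}heptanoic acid | OC(=O)C[C@@H](/C=C/c1ccc(OCOC)cc1)C[C@@H](O[Si](C)(C)C(C)(C)C)CCc1ccc(OCOC)cc1 | intermediate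
20 | tert-butoxyacetylene | CC(C)(C)OC#C | starting material
21 | acid chloride of 19 | ClC(=O)C[C@@H](/C=C/c1ccc(OCOC)cc1)C[C@@H](O[Si](C)(C)C(C)(C)C)CCc1ccc(OCOC)cc1 | intermediate
22 | (3R,5S)-5-[(tert-butyldimethylsilyl)oxy]-7-[4-(methoxymethoxy)phenyl]-3-{(E)-2-[4-(methoxymethoxy)phenyl]ethenyl}hept-1-en-1-one (ketene) | O=C=C[C@@H](/C=C/c1ccc(OCOC)cc1)C[C@@H](O[Si](C)(C)C(C)(C)C)CCc1ccc(OCOC)cc1 | intermediate
23 | 3-tert-butoxy-4-Q-cyclobut-2-en-1-one (both epimers at the ring carbon) | O=C1C=C(OC(C)(C)C)C1[C@@H](/C=C/c1ccc(OCOC)cc1)C[C@@H](O[Si](C)(C)C(C)(C)C)CCc1ccc(OCOC)cc1 | intermediate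
24 | 2-chloro-1,1-dimethoxyethane | COC(CCl)OC | starting material
25 | sodium methoxyacetylide | [Na+].[C-]#COC | intermediate
26 | methoxyacetylene | COC#C | intermediate
27 | 3-tert-butoxy-4-Q-buta-1,3-dien-1-one (vinylketene, Q trans to the ketene CH) | O=C=C/C(OC(C)(C)C)=C/[C@@H](/C=C/c1ccc(OCOC)cc1)C[C@@H](O[Si](C)(C)C(C)(C)C)CCc1ccc(OCOC)cc1 | intermediate
28 | 4-(1-tert-butoxy-2-Q-ethenyl)-3-methoxycyclobut-2-en-1-one | O=C1C=C(OC)C1/C(OC(C)(C)C)=C/[C@@H](/C=C/c1ccc(OCOC)cc1)C[C@@H](O[Si](C)(C)C(C)(C)C)CCc1ccc(OCOC)cc1 | intermediate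
29 | 5-tert-butoxy-3-methoxy-6-Q-hexa-1,3,5-trien-1-one (dienylketene, central double bond cis) | O=C=C/C(OC)=C\C(OC(C)(C)C)=C\[C@@H](/C=C/c1ccc(OCOC)cc1)C[C@@H](O[Si](C)(C)C(C)(C)C)CCc1ccc(OCOC)cc1 | intermediate
30 | 5-tert-butoxy-3-methoxy-6-Q-cyclohexa-2,4-dien-1-one | O=C1C=C(OC)C=C(OC(C)(C)C)C1[C@@H](/C=C/c1ccc(OCOC)cc1)C[C@@H](O[Si](C)(C)C(C)(C)C)CCc1ccc(OCOC)cc1 | intermediate
31 | 3-tert-butoxy-5-methoxy-2-Q-phenol | COc1cc(O)c([C@@H](/C=C/c2ccc(OCOC)cc2)C[C@@H](O[Si](C)(C)C(C)(C)C)CCc2ccc(OCOC)cc2)c(OC(C)(C)C)c1 | intermediate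
32 | 5-tert-butoxy-2-(hydroxymethyl)-3-methoxy-6-Q-phenol | COc1cc(OC(C)(C)C)c([C@@H](/C=C/c2ccc(OCOC)cc2)C[C@@H](O[Si](C)(C)C(C)(C)C)CCc2ccc(OCOC)cc2)c(O)c1CO | intermediate
33 | 4-tert-butoxy-2-hydroxy-6-methoxy-3-Q-benzaldehyde | COc1cc(OC(C)(C)C)c([C@@H](/C=C/c2ccc(OCOC)cc2)C[C@@H](O[Si](C)(C)C(C)(C)C)CCc2ccc(OCOC)cc2)c(O)c1C=O | intermediate
34 | 4-tert-butoxy-6-methoxy-2-(methoxymethoxy)-3-Q-benzaldehyde | COc1cc(OC(C)(C)C)c([C@@H](/C=C/c2ccc(OCOC)cc2)C[C@@H](O[Si](C)(C)C(C)(C)C)CCc2ccc(OCOC)cc2)c(OCOC)c1C=O | intermediate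
35 | 1-[4-tert-butoxy-6-methoxy-2-(methoxymethoxy)-3-Q-phenyl]ethan-1-ol (both carbinol epimers) | COc1cc(OC(C)(C)C)c([C@@H](/C=C/c2ccc(OCOC)cc2)C[C@@H](O[Si](C)(C)C(C)(C)C)CCc2ccc(OCOC)cc2)c(OCOC)c1C(C)O | intermediate
36 | 1-[4-tert-butoxy-6-methoxy-2-(methoxymethoxy)-3-Q-phenyl]ethan-1-one | COc1cc(OC(C)(C)C)c([C@@H](/C=C/c2ccc(OCOC)cc2)C[C@@H](O[Si](C)(C)C(C)(C)C)CCc2ccc(OCOC)cc2)c(OCOC)c1C(C)=O | intermediate
37 | 3-hydroxy-3-[4-(methoxymethoxy)phenyl]-1-[4-tert-butoxy-6-methoxy-2-(methoxymethoxy)-3-Q-phenyl]propan-1-one | COc1cc(OC(C)(C)C)c([C@@H](/C=C/c2ccc(OCOC)cc2)C[C@@H](O[Si](C)(C)C(C)(C)C)CCc2ccc(OCOC)cc2)c(OCOC)c1C(=O)CC(O)c1ccc(OCOC)cc1 | intermediate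
38 | (E)-1-[4-tert-butoxy-6-methoxy-2-(methoxymethoxy)-3-Q-phenyl]-3-[4-(methoxymethoxy)phenyl]prop-2-en-1-one | COc1cc(OC(C)(C)C)c([C@@H](/C=C/c2ccc(OCOC)cc2)C[C@@H](O[Si](C)(C)C(C)(C)C)CCc2ccc(OCOC)cc2)c(OCOC)c1C(=O)/C=C/c1ccc(OCOC)cc1 | intermediate
39 | calyxin A | COc1cc(O)c([C@@H](/C=C/c2ccc(O)cc2)C[C@@H](O)CCc2ccc(O)cc2)c(O)c1C(=O)/C=C/c1ccc(O)cc1 | target

## Step count and risks

Total step count: 19. Longest linear sequence: 17 steps (1 to 39 through steps 1–6, 8–11 and 13–19).

**Step 13 (key benzannulation).** What may go wrong: capture of the donor-substituted vinylketene by the volatile ynol ether may be outrun by ketene dimerisation, by acylation of the product phenol, or by thermal loss of isobutene from the tert-butyl enol ether, so that ring A does not form cleanly. Fallback: ring A is bought as a benzene and joined to C5 by a stereospecific allylic substitution instead of being built. Setting out from alkyne 10 and aldehyde 12, step 8 is run with (−)-MIB to give the carbinol epimer (1S,2E,5S)-5-[(tert-butyldimethylsilyl)oxy]-1,7-bis[4-(methoxymethoxy)phenyl]hept-2-en-1-ol F1, which is esterified (picolinic acid, DCC, DMAP) to its pyridine-2-carboxylate F2. 1-Methoxy-3,5-bis(methoxymethoxy)benzene F3, made from commercial 5-methoxyresorcinol and MOMCl, is lithiated between its two acetal oxygens (n-BuLi, THF, 0 °C) and transmetalated with MgBr2·OEt2 to [4-methoxy-2,6-bis(methoxymethoxy)phenyl]magnesium bromide F4. With CuBr·SMe2 this reagent should displace the picolinate of F2 in the anti-SN2′ sense with 1,3-chirality transfer, giving 5-methoxy-1,3-bis(methoxymethoxy)-2-Q-benzene F5 with the C5 configuration and the (E)-styrene of the main route. Ring lithiation of F5 next to an acetal oxygen (n-BuLi, TMEDA, THF, −40 °C) and a quench with N-methoxy-N-methylacetamide give 1-[6-methoxy-2,4-bis(methoxymethoxy)-3-Q-phenyl]ethan-1-one F6. Claisen–Schmidt condensation of F6 with 12 (KOH, EtOH) gives the protected chalcone (E)-1-[6-methoxy-2,4-bis(methoxymethoxy)-3-Q-phenyl]-3-[4-(methoxymethoxy)phenyl]prop-2-en-1-one F7, and the acid treatment of step 19 removes its five acetals and the silyl ether, so the fallback comes back to the route at 39.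

**Step 11 (ketene–ynol ether cycloaddition).** What may go wrong: the aldoketene 22 may dimerise, or the thermally fragile ynol ether 20 may lose isobutene, faster than the two combine. Fallback: a chloroketene, which is more electrophilic and much less prone to dimerise, replaces the aldoketene and the halogen is removed afterwards. Setting out from acid 19, the dianion (LiN(i-Pr)2, 2.2 equiv, THF, −78 °C) is chlorinated with CCl4 to (3R,5S)-5-[(tert-butyldimethylsilyl)oxy]-2-chloro-7-[4-(methoxymethoxy)phenyl]-3-{(E)-2-[4-(methoxymethoxy)phenyl]ethenyl}heptanoic acid F8 (either C2 epimer serves). The chloroenamine of step 11 converts it into the α-chloro acid chloride F9, Et3N turns this into the alkylchloroketene F10, and 20 traps it as 3-tert-butoxy-4-chloro-4-Q-cyclobut-2-en-1-one F11. Zn dust with TMEDA and AcOH in EtOH at 0 °C then removes the chlorine and the fallback returns to the route at 23.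

**Step 19 (global deprotection).** What may go wrong: during the slow loss of four acetals the 2′-hydroxychalcone may close to the flavanone, methanol or a flanking phenol may add to the enone or to the protonated styrene, and the tert-butyl cation may alkylate ring A. Fallback: the phenols are unmasked before the enone exists and the condensation is run on free phenols. Setting out from ketone 36, the same methanolic HCl removes the three acetals, the silyl ether and the tert-butyl group to give 1-{2,4-dihydroxy-3-[(1E,3R,5S)-5-hydroxy-1,7-bis(4-hydroxyphenyl)hept-1-en-3-yl]-6-methoxyphenyl}ethan-1-one F12. Claisen–Schmidt condensation of F12 with unprotected 4-hydroxybenzaldehyde 11 (KOH, 50% aqueous, EtOH, rt) then gives the chalcone directly, so the route is rejoined at 39 and the enone never meets acid.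

## Further compounds

F1 | step 13 | (1S,2E,5S)-5-[(tert-butyldimethylsilyl)oxy]-1,7-bis[4-(methoxymethoxy)phenyl]hept-2-en-1-ol | O[C@H](c1ccc(OCOC)cc1)/C=C/C[C@@H](O[Si](C)(C)C(C)(C)C)CCc1ccc(OCOC)cc1
F2 | step 13 | (1S,2E,5S)-5-[(tert-butyldimethylsilyl)oxy]-1,7-bis[4-(methoxymethoxy)phenyl]hept-2-en-1-yl pyridine-2-carboxylate | O=C(O[C@H](c1ccc(OCOC)cc1)/C=C/C[C@@H](O[Si](C)(C)C(C)(C)C)CCc1ccc(OCOC)cc1)c1ccccn1
F3 | step 13 | 1-methoxy-3,5-bis(methoxymethoxy)benzene | COCOc1cc(OC)cc(OCOC)c1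
F4 | step 13 | [4-methoxy-2,6-bis(methoxymethoxy)phenyl]magnesium bromide | COCOc1cc(OC)cc(OCOC)c1[Mg]Br
F5 | step 13 | 5-methoxy-1,3-bis(methoxymethoxy)-2-Q-benzene | COCOc1cc(OC)cc(OCOC)c1[C@@H](/C=C/c1ccc(OCOC)cc1)C[C@@H](O[Si](C)(C)C(C)(C)C)CCc1ccc(OCOC)cc1
F6 | step 13 | 1-[6-methoxy-2,4-bis(methoxymethoxy)-3-Q-phenyl]ethan-1-one | CC(=O)c1c(OC)cc(OCOC)c([C@@H](/C=C/c2ccc(OCOC)cc2)C[C@@H](O[Si](C)(C)C(C)(C)C)CCc2ccc(OCOC)cc2)c1OCOC
F7 | step 13 | (E)-1-[6-methoxy-2,4-bis(methoxymethoxy)-3-Q-phenyl]-3-[4-(methoxymethoxy)phenyl]prop-2-en-1-one | COCOc1ccc(/C=C/C(=O)c2c(OC)cc(OCOC)c([C@@H](/C=C/c3ccc(OCOC)cc3)C[C@@H](O[Si](C)(C)C(C)(C)C)CCc3ccc(OCOC)cc3)c2OCOC)cc1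
F8 | step 11 | (3R,5S)-5-[(tert-butyldimethylsilyl)oxy]-2-chloro-7-[4-(methoxymethoxy)phenyl]-3-{(E)-2-[4-(methoxymethoxy)phenyl]ethenyl}heptanoic acid (C2 epimers) | OC(=O)C(Cl)[C@@H](/C=C/c1ccc(OCOC)cc1)C[C@@H](O[Si](C)(C)C(C)(C)C)CCc1ccc(OCOC)cc1
F9 | step 11 | acid chloride of F8 | ClC(=O)C(Cl)[C@@H](/C=C/c1ccc(OCOC)cc1)C[C@@H](O[Si](C)(C)C(C)(C)C)CCc1ccc(OCOC)cc1
F10 | step 11 | alkylchloroketene from F9 | O=C=C(Cl)[C@@H](/C=C/c1ccc(OCOC)cc1)C[C@@H](O[Si](C)(C)C(C)(C)C)CCc1ccc(OCOC)cc1
F11 | step 11 | 3-tert-butoxy-4-chloro-4-Q-cyclobut-2-en-1-one | O=C1C=C(OC(C)(C)C)C1(Cl)[C@@H](/C=C/c1ccc(OCOC)cc1)C[C@@H](O[Si](C)(C)C(C)(C)C)CCc1ccc(OCOC)cc1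
F12 | step 19 | 1-{2,4-dihydroxy-3-[(1E,3R,5S)-5-hydroxy-1,7-bis(4-hydroxyphenyl)hept-1-en-3-yl]-6-methoxyphenyl}ethan-1-one | COc1cc(O)c([C@@H](/C=C/c2ccc(O)cc2)C[C@@H](O)CCc2ccc(O)cc2)c(O)c1C(C)=O
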